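(The rate constants are assumed; the flask was simulated.)

Take the logarithm of the equilibrium constant of the first step before anything else, and set the flasks out in powers of ten.

    L + J ⇌ J + G (K1 = 0.711, k1 = 37.5 M⁻¹ min⁻¹, Ea1 = 57.0 kJ mol⁻¹, ΔH1 = −34.0 kJ mol⁻¹)
    J + G ⇌ J.G (K2 = 12 M⁻¹, k2 = 87.1 M⁻¹ min⁻¹, Ea2 = 58.0 kJ mol⁻¹, ΔH2 = −56.0 kJ mol⁻¹)
    Z + J.G → J + Q (k3 = 11.3 M⁻¹ min⁻¹, Ea3 = 48.0 kJ mol⁻¹)
    Z + Q → Z.Q (k4 = 0.358 M⁻¹ min⁻¹, Ea4 = 48.0 kJ mol⁻¹)
    E ⇌ Q, rate k5*(cs5 - [Q]) while solid is left; crystals form when [Q] > cs5 (cs5 = 20 mM, k5 = 14.6 min⁻¹)
    (constants at 25 °C)

| flask | L | Z | J | temperature | time |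
|---|---|---|---|---|---|
| summer | 0.10 M | 0.120 M | 2.5 mM | 5 °C | 15 min |
| dawn | 0.10 M | 0.120 M | 2.5 mM | 25 °C | 15 min |
| autumn | 0.10 M | 0.120 M | 2.5 mM | 45 °C | 15 min |

- the flask with the highest amount of G, in percent of the L charged ("all alike" if they lie within 1.5 percentage points) (summer / dawn / autumn / all alike)
- final G, as a percentage of the L charged, in summer
- final G, as a percentage of the L charged, in dawn
- final G, as a percentage of the L charged, in autumn

- for Q the E are counted in
- as a solid, counted per litre of solution: E
- the list of constants is for 25 °C, to be carried to other temperatures by the activation energies and enthalpies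

**What matters.** J stands on both sides of the first step, so at its balance c(G)/c(L) equals that step's equilibrium constant, whatever c(J) is. I tested each given number against this ratio. An error in the constant at 25 °C passes one to one in logarithms. The enthalpy of the step carries the shift with temperature, so it matters as much. The rate constant and activation energy stay out of the ratio and say how soon it is reached. I set the later steps and the solubility aside, since they act on what leaves L and G.

**The numbers.** The logarithm of 0.711 is −0.148. The enthalpy adds 0.428 for summer and −0.374 for autumn, so autumn has the ceiling ratio, the highest c(G)/c(L) the first step allows, of 0.300. That caps G at 23.1% of L and G together, but taking 0.5 of the enthalpy gives 31.6%, so the enthalpy must be known well.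

**Reaching it.** I gave the rate constant the square root of its factor 22 each way from dawn, and counted J as free. The half-lives of approach came to 22.8 min in summer, 3.07 min in dawn and 0.363 min in autumn. Against 15 min, that put summer under kinetic control and autumn under thermodynamic control. I reckoned G at 24.0% in summer, 40.1% in dawn and 23.1% in autumn, so dawn came highest.

**Forecast.** The forecast gave 16%, 32% and 21%, and named dawn “as the best compromise”.

**The result.** The flasks gave 16.2% in summer, 32.3% in dawn and 20.7% in autumn, so dawn held the most G, and each lay below my figure . In autumn the relaxation half-life of the first step was 0.426 min, far shorter than the 15 min run. There c(G)/c(L) stood at 0.295, beside the ceiling ratio 0.300. The neighbour is the autumn flask with 0.48 M of Z. Z is absent from the first step, so I expected the same 0.300 there. It gave 15.7% of G on 56% of L, a ratio of 0.280.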